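**Strategy**

Everything rests on cutting ring C of the upper unit T at C2=C3. O1–C2 is carried as the aryl ester of 3,4-dibenzyloxybenzoic acid and C3–C4 as the vinyl group of a 1,1-diarylallyl unit whose methine, the future C4 of T, already bears C6 of the middle unit M. Titanium methylenation of the ester and ring-closing metathesis turn the ester carbonyl and the vinyl group into the C2=C3 enol ether of a 2-aryl-4H-chromene in one operation, so the benzylic O1–C2 bond is never ionised. The precursor is the benzylated, 8-brominated epicatechin-(4β→8)-catechin dimer with an (R)-1-arylallyl group at C6 of M and the neighbouring phenol acylated.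

Key step: step 12

Remark: 3,5-dibenzyloxyphenol, 3,4-dibenzyloxybenzoic acid and 3,4,5-tris(benzyloxy)benzoic acid are taken as purchasable building blocks. The bromine at C8 of unit M is a blocking group that is carried to the last step. "M–B dimer" below means the unit defined in compound 9.

**Route**

Step 1
Reactants: 1 (−)-epicatechin
Product: 2 5,7,3',4'-tetra-O-benzyl-(−)-epicatechin (2R,3R, free 3-OH)
Conditions: BnBr (4.4 equiv), K2CO3, DMF, 0 °C to rt, argon
Reagents that add atoms: benzyl bromide, BrCc1ccccc1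
Why: Williamson etherification with a carbonate base alkylates only the four phenols and leaves the secondary C3 alcohol and both stereocentres untouched.

Step 2
Reactants: 2 5,7,3',4'-tetra-O-benzyl-(−)-epicatechin
Product: 3 3-O-TBS ether of 2
Conditions: TBSCl, imidazole, DMF, 40 °C
Reagents that add atoms: tert-butyldimethylsilyl chloride, CC(C)(C)[Si](C)(C)Cl
Why: Silylation of the only free hydroxyl gives an ether that is stable to base, hydride and titanium reagents and that later shields one face of C4.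

Step 3
Reactants: 3 3-O-TBS ether
Product: 4 4β-(2-ethoxyethoxy) derivative of 3 (2,3-cis, 3,4-trans)
Conditions: DDQ (2 equiv), 2-ethoxyethanol (5 equiv), CH2Cl2, rt
Reagents that add atoms: 2-ethoxyethanol, CCOCCO
Why: DDQ abstracts hydride from benzylic C4, which is activated by O1 and the 5- and 7-benzyloxy groups (oxidative benzylic etherification), and the alcohol should add to the cation anti to the C3 silyloxy group, which sets C4 as 4β.

Step 4
Reactants: 4 4β-(2-ethoxyethoxy) flavan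
Product: 5 8-bromo derivative of 4
Conditions: NBS (1.05 equiv), CH2Cl2, −40 °C to 0 °C
Reagents that add atoms: N-bromosuccinimide, O=C1CCC(=O)N1Br
Why: Electrophilic aromatic bromination goes to C8, the more reactive of the two free positions of ring A in benzylated flavans, under neutral conditions that spare the C4 ether.

Step 5
Reactants: 5 8-bromo flavan
Product: 6 8-bromo-6-iodo derivative of 4
Conditions: NIS (1.5 equiv), NaHCO3, MeCN/CH2Cl2, rt, dark
Reagents that add atoms: N-iodosuccinimide, O=C1CCC(=O)N1I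
Why: Electrophilic aromatic iodination takes the last free position of the trioxygenated ring A (C6), which remains more nucleophilic than the catechol diether ring, and installs a C–I bond that can later be addressed beside the C8 bromide.

Step 6
Reactants: 7 (+)-catechin
Product: 8 3,5,7,3',4'-penta-O-benzyl-(+)-catechin (2R,3S)
Conditions: NaH (5.5 equiv), BnBr (5.5 equiv), DMF, −20 °C to rt
Reagents that add atoms: benzyl bromide, BrCc1ccccc1
Why: Exhaustive Williamson etherification with a strong base benzylates the four phenols and the C3 alcohol, so that this hydroxyl, which is free in the target, stays masked until the final hydrogenolysis.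

Step 7
Reactants: 6 8-bromo-6-iodo flavan electrophile, 8 penta-O-benzylcatechin
Product: 9 M–B dimer iodide: 8-bromo-6-iodo-5,7,3',4'-tetra-O-benzyl-3-O-TBS-epicatechin-(4β→8)-3,5,7,3',4'-penta-O-benzylcatechin
Conditions: 8 (3 equiv), TMSOTf (0.5 equiv), CH2Cl2, −78 °C to −40 °C, then Et3N
Reagents that add atoms: none
Why: Lewis acid ionisation of the C4 ether gives a benzylic cation that C8 of the excess catechin nucleophile captures in a Friedel–Crafts alkylation anti to the C3 silyloxy group (new C4 centre 4β, 3,4-trans), while the halogens at C6 and C8 of the electrophile exclude self-condensation.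

Step 8
Reactants: 9 M–B dimer iodide
Product: 10 (E)-3-(M–B dimer-6-yl)prop-2-en-1-ol
Conditions: (E)-Bu3SnCH=CHCH2OH (1.5 equiv), Pd(PPh3)4 (10 mol%), CuI (20 mol%), CsF (2 equiv), DMF, 50 °C
Reagents that add atoms: (E)-3-(tributylstannyl)prop-2-en-1-ol, CCCC[Sn](CCCC)(CCCC)/C=C/CO
Why: Stille coupling takes place at the aryl iodide, which adds to zerovalent palladium far faster than the aryl bromide, and transfers the alkenyl group with retention of its E geometry.

Step 9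
Reactants: 10 cinnamyl-type alcohol
Product: 11 methyl carbonate of 10
Conditions: ClCO2Me, pyridine, CH2Cl2, 0 °C
Reagents that add atoms: methyl chloroformate, COC(=O)Cl
Why: Acylation of the primary allylic alcohol gives the carbonate leaving group needed for allyl–iridium formation without touching any stereocentre.

Step 10
Reactants: 11 cinnamyl-type methyl carbonate, 12 3,5-dibenzyloxyphenol
Product: 13 2-[(1R)-1-(M–B dimer-6-yl)prop-2-en-1-yl]-3,5-dibenzyloxyphenol
Conditions: [Ir(cod)Cl]2 (4 mol%), BINOL-derived N,N-bis(1-phenylethyl)phosphoramidite (8 mol%, antipode chosen for the (R) centre, catalyst preformed with n-PrNH2), 12 (3 equiv), THF, rt to 40 °C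
Reagents that add atoms: none
Why: In this iridium-catalysed asymmetric allylic substitution of Friedel–Crafts type the cyclometalated iridium–phosphoramidite complex ionises the carbonate, the phenoxide generated by the liberated methoxide attacks through its soft ortho carbon at the aryl-substituted allyl terminus (branched product), and the chiral ligand fixes the face of attack and hence the (R) configuration of the new diarylmethine.

Step 11
Reactants: 13 allylated phenol, 14 3,4-dibenzyloxybenzoic acid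
Product: 15 2-[(1R)-1-(M–B dimer-6-yl)prop-2-en-1-yl]-3,5-dibenzyloxyphenyl 3,4-dibenzyloxybenzoate
Conditions: DCC, DMAP, CH2Cl2, rt
Reagents that add atoms: none
Why: Steglich esterification acylates the only hydroxyl group under neutral conditions that cannot epimerise the doubly benzylic allylic centre.

Step 12
Reactants: 15 aryl ester with 1,1-diarylallyl group
Product: 17 (4R)-5,7-dibenzyloxy-2-(3,4-dibenzyloxyphenyl)-4-(M–B dimer-6-yl)-4H-chromene, via enol ether 16 (not isolated)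
Conditions: Cp2TiMe2 (3 equiv), toluene/THF, 70 °C, dark; solution passed through basic Al2O3 under argon; then second-generation Grubbs catalyst (H2IMes)(PCy3)Cl2Ru=CHPh (15 mol%), 1,4-benzoquinone (20 mol%), toluene, 70 °C, argon purge
Reagents that add atoms: none
Why: Thermolysis of Cp2TiMe2 gives Cp2Ti=CH2, which adds to the ester carbonyl and cycloreverts to titanocene oxide and the aryl 1-arylvinyl ether 16; the ruthenium benzylidene then exchanges onto the terminal vinyl carbon, and the alkylidene now on C3 closes the ring by [2+2] cycloaddition to the 1,1-disubstituted enol ether and retro-[2+2] with loss of ethene. The closest known reaction type is the olefinic ester cyclisation, that is ester methylenation followed by enol ether ring-closing metathesis, as used for cyclic enol ethers and C1-substituted glycals. Ring C of unit T is closed as a six-membered ring by ring-closing metathesis between C2 (the former ester carbon, still bonded to O1) and C3 (the internal vinyl carbon), which leaves the new double bond endocyclic. No stereocentre is created, and the C4 diarylmethine set in step 10 is not touched because neither acid nor strong base is present. The step needs methylenation of one carbonyl only, which is secured because the ester is the sole carbonyl group of 15, and ring closure faster than migration of the allyl double bond toward C4, which is favoured by the vinyl group being the only monosubstituted alkene, by the ortho arrangement on ring A that holds the two alkenes close, and by 1,4-benzoquinone as a scavenger of ruthenium hydrides.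

Step 13
Reactants: 17 2-aryl-4H-chromene
Product: 19 protected trimer with free 3-OH in unit T (unit T 2R,3R,4R), via epoxide 18 (not isolated)
Conditions: DMDO (acetone solution, 1.5 equiv), CH2Cl2, −78 °C to −40 °C; volatiles removed cold; LiBHEt3 (3 equiv), THF, −78 °C to 0 °C
Reagents that add atoms: dimethyldioxirane, CC1(C)OO1
Why: Dioxirane epoxidation of the enol ether should occur anti to the quasi-axial C4 aryl group (sets C3), and hydride then opens the enol ether epoxide at the acetal-type C2 with inversion, approaching axially and anti to the C3–O bond as in the reductive trans opening of 1-aryl glycal epoxides (sets C2), which gives the 2,3-cis-3,4-trans array.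

Step 14
Reactants: 19 silyl-protected alcohol
Product: 20 diol with free 3-OH in units T and M
Conditions: TBAF (3 equiv), THF, rt to 50 °C
Reagents that add atoms: none
Why: Fluoride-induced desilylation frees the C3 hydroxyl of unit M without affecting benzyl ethers, the aryl bromide or any stereocentre.

Step 15
Reactants: 20 diol, 21 3,4,5-tris(benzyloxy)benzoic acid
Product: 22 bis(3,4,5-tri-O-benzylgalloyl) ester of 20 (at O3 of units T and M)
Conditions: 21 (4 equiv), DCC (4 equiv), DMAP (2 equiv), CH2Cl2, rt to 40 °C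
Reagents that add atoms: none
Why: Steglich esterification acylates the two secondary C3 hydroxyls, the only free hydroxyl groups, with retention at both carbinol centres.

Step 16
Reactants: 22 fully protected trimer digallate
Product: 23 target
Conditions: H2 (1 atm), Pd(OH)2/C, THF/MeOH/H2O, rt
Reagents that add atoms: none
Why: Catalytic hydrogenolysis cleaves the nineteen benzyl ethers and the C8 carbon–bromine bond, while the gallate esters, the interflavan bonds and the ring C ether bonds should be retained.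

**Compound list**

1 | (−)-epicatechin, (2R,3R) | O[C@@H]1Cc2c(O)cc(O)cc2O[C@@H]1c1ccc(O)c(O)c1 | starting material
2 | 5,7,3',4'-tetra-O-benzyl-(−)-epicatechin, (2R,3R) | O[C@@H]1Cc2c(OCc5ccccc5)cc(OCc5ccccc5)cc2O[C@@H]1c1ccc(OCc5ccccc5)c(OCc5ccccc5)c1 | intermediate
3 | 5,7,3',4'-tetra-O-benzyl-3-O-TBS-(−)-epicatechin | CC(C)(C)[Si](C)(C)O[C@@H]1Cc2c(OCc5ccccc5)cc(OCc5ccccc5)cc2O[C@@H]1c1ccc(OCc5ccccc5)c(OCc5ccccc5)c1 | intermediate
4 | 4β-(2-ethoxyethoxy)-5,7,3',4'-tetra-O-benzyl-3-O-TBS-epicatechin (2,3-cis, 3,4-trans) | c2c(OCc5ccccc5)cc3c(c2OCc5ccccc5)[C@H](OCCOCC)[C@@H](O[Si](C)(C)C(C)(C)C)[C@@H](c2ccc(OCc5ccccc5)c(OCc5ccccc5)c2)O3 | intermediate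
5 | 8-bromo derivative of 4 | c2c(OCc5ccccc5)c(Br)c3c(c2OCc5ccccc5)[C@H](OCCOCC)[C@@H](O[Si](C)(C)C(C)(C)C)[C@@H](c2ccc(OCc5ccccc5)c(OCc5ccccc5)c2)O3 | intermediate
6 | 8-bromo-6-iodo derivative of 4 | Ic2c(OCc5ccccc5)c(Br)c3c(c2OCc5ccccc5)[C@H](OCCOCC)[C@@H](O[Si](C)(C)C(C)(C)C)[C@@H](c2ccc(OCc5ccccc5)c(OCc5ccccc5)c2)O3 | intermediate
7 | (+)-catechin, (2R,3S) | Oc1cc(O)c2c(c1)O[C@H](c1ccc(O)c(O)c1)[C@@H](O)C2 | starting material
8 | 3,5,7,3',4'-penta-O-benzyl-(+)-catechin | c2c(OCc5ccccc5)cc(OCc5ccccc5)c4c2O[C@H](c2ccc(OCc5ccccc5)c(OCc5ccccc5)c2)[C@@H](OCc5ccccc5)C4 | intermediate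
9 | M–B dimer iodide: 8-bromo-6-iodo-5,7,3',4'-tetra-O-benzyl-3-O-TBS-epicatechin-(4β→8)-penta-O-benzylcatechin | Ic2c(OCc5ccccc5)c(Br)c3c(c2OCc5ccccc5)[C@H](c2c(OCc5ccccc5)cc(OCc5ccccc5)c4c2O[C@H](c2ccc(OCc5ccccc5)c(OCc5ccccc5)c2)[C@@H](OCc5ccccc5)C4)[C@@H](O[Si](C)(C)C(C)(C)C)[C@@H](c2ccc(OCc5ccccc5)c(OCc5ccccc5)c2)O3 | intermediate
10 | (E)-3-(M–B dimer-6-yl)prop-2-en-1-ol | OC/C=C/c2c(OCc5ccccc5)c(Br)c3c(c2OCc5ccccc5)[C@H](c2c(OCc5ccccc5)cc(OCc5ccccc5)c4c2O[C@H](c2ccc(OCc5ccccc5)c(OCc5ccccc5)c2)[C@@H](OCc5ccccc5)C4)[C@@H](O[Si](C)(C)C(C)(C)C)[C@@H](c2ccc(OCc5ccccc5)c(OCc5ccccc5)c2)O3 | intermediate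
11 | (E)-3-(M–B dimer-6-yl)prop-2-en-1-yl methyl carbonate | COC(=O)OC/C=C/c2c(OCc5ccccc5)c(Br)c3c(c2OCc5ccccc5)[C@H](c2c(OCc5ccccc5)cc(OCc5ccccc5)c4c2O[C@H](c2ccc(OCc5ccccc5)c(OCc5ccccc5)c2)[C@@H](OCc5ccccc5)C4)[C@@H](O[Si](C)(C)C(C)(C)C)[C@@H](c2ccc(OCc5ccccc5)c(OCc5ccccc5)c2)O3 | intermediate
12 | 3,5-dibenzyloxyphenol | Oc1cc(OCc5ccccc5)cc(OCc5ccccc5)c1 | starting material
13 | 2-[(1R)-1-(M–B dimer-6-yl)prop-2-en-1-yl]-3,5-dibenzyloxyphenol | C=C[C@@H](c2c(OCc5ccccc5)c(Br)c3c(c2OCc5ccccc5)[C@H](c2c(OCc5ccccc5)cc(OCc5ccccc5)c4c2O[C@H](c2ccc(OCc5ccccc5)c(OCc5ccccc5)c2)[C@@H](OCc5ccccc5)C4)[C@@H](O[Si](C)(C)C(C)(C)C)[C@@H](c2ccc(OCc5ccccc5)c(OCc5ccccc5)c2)O3)c2c(OCc5ccccc5)cc(OCc5ccccc5)cc2O | intermediate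
14 | 3,4-dibenzyloxybenzoic acid | O=C(O)c1ccc(OCc5ccccc5)c(OCc5ccccc5)c1 | starting material
15 | 2-[(1R)-1-(M–B dimer-6-yl)prop-2-en-1-yl]-3,5-dibenzyloxyphenyl 3,4-dibenzyloxybenzoate | C=C[C@@H](c2c(OCc5ccccc5)c(Br)c3c(c2OCc5ccccc5)[C@H](c2c(OCc5ccccc5)cc(OCc5ccccc5)c4c2O[C@H](c2ccc(OCc5ccccc5)c(OCc5ccccc5)c2)[C@@H](OCc5ccccc5)C4)[C@@H](O[Si](C)(C)C(C)(C)C)[C@@H](c2ccc(OCc5ccccc5)c(OCc5ccccc5)c2)O3)c2c(OCc5ccccc5)cc(OCc5ccccc5)cc2OC(=O)c1ccc(OCc5ccccc5)c(OCc5ccccc5)c1 | intermediate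
16 | 2-[(1R)-1-(M–B dimer-6-yl)prop-2-en-1-yl]-3,5-dibenzyloxyphenyl 1-(3,4-dibenzyloxyphenyl)vinyl ether | C=C[C@@H](c2c(OCc5ccccc5)c(Br)c3c(c2OCc5ccccc5)[C@H](c2c(OCc5ccccc5)cc(OCc5ccccc5)c4c2O[C@H](c2ccc(OCc5ccccc5)c(OCc5ccccc5)c2)[C@@H](OCc5ccccc5)C4)[C@@H](O[Si](C)(C)C(C)(C)C)[C@@H](c2ccc(OCc5ccccc5)c(OCc5ccccc5)c2)O3)c2c(OCc5ccccc5)cc(OCc5ccccc5)cc2OC(=C)c1ccc(OCc5ccccc5)c(OCc5ccccc5)c1 | intermediate (not isolated)
17 | (4R)-5,7-dibenzyloxy-2-(3,4-dibenzyloxyphenyl)-4-(M–B dimer-6-yl)-4H-chromene (unit T with C2=C3) | C1=C(c6ccc(OCc5ccccc5)c(OCc5ccccc5)c6)Oc2cc(OCc5ccccc5)cc(OCc5ccccc5)c2[C@@H]1c2c(OCc5ccccc5)c(Br)c3c(c2OCc5ccccc5)[C@H](c2c(OCc5ccccc5)cc(OCc5ccccc5)c4c2O[C@H](c2ccc(OCc5ccccc5)c(OCc5ccccc5)c2)[C@@H](OCc5ccccc5)C4)[C@@H](O[Si](C)(C)C(C)(C)C)[C@@H](c2ccc(OCc5ccccc5)c(OCc5ccccc5)c2)O3 | intermediate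
18 | 2,3-epoxide of 17, epoxide oxygen anti to the C4 substituent | O6[C@@H]1[C@@H](c2c(OCc5ccccc5)c(Br)c3c(c2OCc5ccccc5)[C@H](c2c(OCc5ccccc5)cc(OCc5ccccc5)c4c2O[C@H](c2ccc(OCc5ccccc5)c(OCc5ccccc5)c2)[C@@H](OCc5ccccc5)C4)[C@@H](O[Si](C)(C)C(C)(C)C)[C@@H](c2ccc(OCc5ccccc5)c(OCc5ccccc5)c2)O3)c2c(OCc5ccccc5)cc(OCc5ccccc5)cc2O[C@@]16c1ccc(OCc5ccccc5)c(OCc5ccccc5)c1 | intermediate (not isolated)
19 | protected trimer, unit T as (2R,3R,4R)-flavan-3-ol with free 3-OH, unit M 3-O-TBS, 8-bromo | O[C@@H]1[C@@H](c2c(OCc5ccccc5)c(Br)c3c(c2OCc5ccccc5)[C@H](c2c(OCc5ccccc5)cc(OCc5ccccc5)c4c2O[C@H](c2ccc(OCc5ccccc5)c(OCc5ccccc5)c2)[C@@H](OCc5ccccc5)C4)[C@@H](O[Si](C)(C)C(C)(C)C)[C@@H](c2ccc(OCc5ccccc5)c(OCc5ccccc5)c2)O3)c2c(OCc5ccccc5)cc(OCc5ccccc5)cc2O[C@@H]1c1ccc(OCc5ccccc5)c(OCc5ccccc5)c1 | intermediate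
20 | protected trimer diol, free 3-OH in units T and M | O[C@@H]1[C@@H](c2c(OCc5ccccc5)c(Br)c3c(c2OCc5ccccc5)[C@H](c2c(OCc5ccccc5)cc(OCc5ccccc5)c4c2O[C@H](c2ccc(OCc5ccccc5)c(OCc5ccccc5)c2)[C@@H](OCc5ccccc5)C4)[C@@H](O)[C@@H](c2ccc(OCc5ccccc5)c(OCc5ccccc5)c2)O3)c2c(OCc5ccccc5)cc(OCc5ccccc5)cc2O[C@@H]1c1ccc(OCc5ccccc5)c(OCc5ccccc5)c1 | intermediate
21 | 3,4,5-tris(benzyloxy)benzoic acid | O=C(O)c1cc(OCc5ccccc5)c(OCc5ccccc5)c(OCc5ccccc5)c1 | starting material
22 | fully benzylated 8-bromo trimer 3,3-di-O-(tri-O-benzylgalloyl) ester (units T and M) | O=C(O[C@@H]1[C@@H](c2c(OCc5ccccc5)c(Br)c3c(c2OCc5ccccc5)[C@H](c2c(OCc5ccccc5)cc(OCc5ccccc5)c4c2O[C@H](c2ccc(OCc5ccccc5)c(OCc5ccccc5)c2)[C@@H](OCc5ccccc5)C4)[C@@H](OC(=O)c2cc(OCc5ccccc5)c(OCc5ccccc5)c(OCc5ccccc5)c2)[C@@H](c2ccc(OCc5ccccc5)c(OCc5ccccc5)c2)O3)c2c(OCc5ccccc5)cc(OCc5ccccc5)cc2O[C@@H]1c1ccc(OCc5ccccc5)c(OCc5ccccc5)c1)c1cc(OCc5ccccc5)c(OCc5ccccc5)c(OCc5ccccc5)c1 | intermediate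
23 | target | O=C(O[C@@H]1[C@@H](c2c(O)cc3c(c2O)[C@H](c2c(O)cc(O)c4c2O[C@H](c2ccc(O)c(O)c2)[C@@H](O)C4)[C@@H](OC(=O)c2cc(O)c(O)c(O)c2)[C@@H](c2ccc(O)c(O)c2)O3)c2c(O)cc(O)cc2O[C@@H]1c1ccc(O)c(O)c1)c1cc(O)c(O)c(O)c1 | target

**Step count and risks**

Total step count: 16. Longest linear sequence: 15 steps (steps 1 to 5 and 7 to 16, from (−)-epicatechin).

Steps most likely to fail:

Step 12. Ruthenium hydride species may move the allyl double bond into conjugation with the two aryl groups, which would also erase the C4 centre. The alkylidene may stall at the crowded, electron-rich enol ether, or the enol ether may hydrolyse on handling. The fallback closes ring C through O1–C2 by hemiketalisation and dehydration instead of metathesis, and sets out from 13. Hydroboration–oxidation of the vinyl group (9-BBN, THF; NaBO3, H2O) should give the 3,3-diarylpropan-1-ol F1. Parikh–Doering oxidation (SO3·pyridine, DMSO, iPr2NEt) should give the aldehyde, which rests as the chroman-2-ol F2. Addition of 3,4-dibenzyloxyphenylmagnesium bromide opens the lactol to the benzylic diol F3, and MnO2 oxidises the benzylic alcohol to the hydroxy ketone F4. PPTS in toluene with molecular sieves then dehydrates the cyclic hemiketal of F4, and the route is rejoined at 17.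

Step 10. The phenoxide may react through oxygen or through its para carbon, attack may occur at the unsubstituted allyl terminus, uncatalysed ionisation of the electron-rich carbonate may compete, or the ligand may control the crowded terminus poorly. The fallback makes the C–C bond by a sigmatropic shift and sets out from 10 and 12. Mitsunobu etherification (PPh3, DIAD, THF) should give the aryl cinnamyl ether F5. Its aromatic Claisen rearrangement (N,N-diethylaniline, 170 °C) can deliver the aryl-bearing carbon only to the ortho position. It should give 13 together with its epimer at the new centre, the epimeric phenol F6, from which 13 is separated by chromatography. The route is rejoined at 13.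

Step 13. The labile epoxide may collapse by hydride shift or ring opening before reduction, or hydride may be delivered syn to the C3 oxygen, which would give the 2,3-trans isomer.

**Further compounds**

F1 | step 12 | 3-(2-hydroxy-4,6-dibenzyloxyphenyl)-3-(M–B dimer-6-yl)propan-1-ol, diarylmethine configured as in 13 | OCC[C@@H](c2c(OCc5ccccc5)c(Br)c3c(c2OCc5ccccc5)[C@H](c2c(OCc5ccccc5)cc(OCc5ccccc5)c4c2O[C@H](c2ccc(OCc5ccccc5)c(OCc5ccccc5)c2)[C@@H](OCc5ccccc5)C4)[C@@H](O[Si](C)(C)C(C)(C)C)[C@@H](c2ccc(OCc5ccccc5)c(OCc5ccccc5)c2)O3)c2c(OCc5ccccc5)cc(OCc5ccccc5)cc2O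
F2 | step 12 | 5,7-dibenzyloxy-4-(M–B dimer-6-yl)chroman-2-ol, mixture of anomers | OC1C[C@@H](c2c(OCc5ccccc5)c(Br)c3c(c2OCc5ccccc5)[C@H](c2c(OCc5ccccc5)cc(OCc5ccccc5)c4c2O[C@H](c2ccc(OCc5ccccc5)c(OCc5ccccc5)c2)[C@@H](OCc5ccccc5)C4)[C@@H](O[Si](C)(C)C(C)(C)C)[C@@H](c2ccc(OCc5ccccc5)c(OCc5ccccc5)c2)O3)c2c(OCc5ccccc5)cc(OCc5ccccc5)cc2O1
F3 | step 12 | 1-(3,4-dibenzyloxyphenyl)-3-(2-hydroxy-4,6-dibenzyloxyphenyl)-3-(M–B dimer-6-yl)propan-1-ol, mixture of carbinol epimers | OC(C[C@@H](c2c(OCc5ccccc5)c(Br)c3c(c2OCc5ccccc5)[C@H](c2c(OCc5ccccc5)cc(OCc5ccccc5)c4c2O[C@H](c2ccc(OCc5ccccc5)c(OCc5ccccc5)c2)[C@@H](OCc5ccccc5)C4)[C@@H](O[Si](C)(C)C(C)(C)C)[C@@H](c2ccc(OCc5ccccc5)c(OCc5ccccc5)c2)O3)c2c(OCc5ccccc5)cc(OCc5ccccc5)cc2O)c1ccc(OCc5ccccc5)c(OCc5ccccc5)c1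
F4 | step 12 | 1-(3,4-dibenzyloxyphenyl)-3-(2-hydroxy-4,6-dibenzyloxyphenyl)-3-(M–B dimer-6-yl)propan-1-one | O=C(C[C@@H](c2c(OCc5ccccc5)c(Br)c3c(c2OCc5ccccc5)[C@H](c2c(OCc5ccccc5)cc(OCc5ccccc5)c4c2O[C@H](c2ccc(OCc5ccccc5)c(OCc5ccccc5)c2)[C@@H](OCc5ccccc5)C4)[C@@H](O[Si](C)(C)C(C)(C)C)[C@@H](c2ccc(OCc5ccccc5)c(OCc5ccccc5)c2)O3)c2c(OCc5ccccc5)cc(OCc5ccccc5)cc2O)c1ccc(OCc5ccccc5)c(OCc5ccccc5)c1
F5 | step 10 | 3,5-dibenzyloxyphenyl (E)-3-(M–B dimer-6-yl)prop-2-en-1-yl ether | c1c(OCc5ccccc5)cc(OCc5ccccc5)cc1OC/C=C/c2c(OCc5ccccc5)c(Br)c3c(c2OCc5ccccc5)[C@H](c2c(OCc5ccccc5)cc(OCc5ccccc5)c4c2O[C@H](c2ccc(OCc5ccccc5)c(OCc5ccccc5)c2)[C@@H](OCc5ccccc5)C4)[C@@H](O[Si](C)(C)C(C)(C)C)[C@@H](c2ccc(OCc5ccccc5)c(OCc5ccccc5)c2)O3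
F6 | step 10 | epimer of 13 at the diarylmethine, (1S) | C=C[C@H](c2c(OCc5ccccc5)c(Br)c3c(c2OCc5ccccc5)[C@H](c2c(OCc5ccccc5)cc(OCc5ccccc5)c4c2O[C@H](c2ccc(OCc5ccccc5)c(OCc5ccccc5)c2)[C@@H](OCc5ccccc5)C4)[C@@H](O[Si](C)(C)C(C)(C)C)[C@@H](c2ccc(OCc5ccccc5)c(OCc5ccccc5)c2)O3)c2c(OCc5ccccc5)cc(OCc5ccccc5)cc2O
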